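More X than J charged is impossible when each X takes up one J, so J is the limiting reagent. X in the flask therefore stands at 50.0% of the Q charged at most, and I name this the J ceiling: J charged over Q charged.

| flask | Q | J | L | remark | time |
|---|---|---|---|---|---|
| amber | 1 M | 0.50 M | 2 M | run made earlier |  |
| flask | 1.0 M | 0.500 M | 1.00 M |  | 20 h |

amber run (percent of the Q charged)

| time / min | Q / % | X / % |
|---|---|---|
| 15.0 | 91.8 | 9.1 |
| 40.0 | 86.5 | 13.7 |
| 80.0 | 79.8 | 18.7 |
| 120 | 77.8 | 22.4 |

(standard deviation of a reading: 0.5 percentage points)

- the reaction counts as stopped when no species that holds the Q changes by six tenths of a point or more over the second half of the time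

* the state of affairs at 20 h: stopped, and by what, or still going (forward and back rates have come level / it is still moving / all of Q has reacted / J has run out first)
* part of the Q gone at 20 h
* the X standing at 20 h, as a percentage of the Q charged
* amount of X if the flask were left three thousand times as long, in percent of the Q charged

Now the balance. At the last amber reading X stands at 22.4%, so J charged minus X formed leaves 0.276 M of J, if J goes into X and nowhere else. A rate following the product of Q and J would then be 0.429 of its starting value. The last gain per minute is 0.152 of the first, a steeper fall, so I expect X to level off below the ceiling.

To place that level, I take the last two equal intervals of the amber run, whose gains in X stand in the ratio 0.740. If later gains shrink by that ratio, they sum to a plateau of 32.9%, approached with a time constant of 2.21 h, shorter than 20 h.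

The weak link is that ratio, built from two small differences of readings good to 0.5 percentage points. Reforged on the Q column, the same sum gives 23.1%. Amber held more L, and one run cannot show what L does, so I carry the plateau over unchanged. I commit to a flask level by 20 h, with X between 23.1% and 32.9%.

The forecast differs: it is still moving, 34% of Q gone, X at 33%, and 50% in the long run, on the ground that “If J is truly stoichiometric, it caps X at 50% at very long times”.

The flask gives: forward and back rates have come level, with 32.8% of Q gone, X at 32.8%, and 32.8% in the long run.

    Q + J ⇌ X (K = 5.70 L mol⁻¹, k = 4.00 × 10⁻⁴ L mol⁻¹ s⁻¹)
    L + J ⇌ G (K = 1.10 L mol⁻¹, k = 0.00110 L mol⁻¹ s⁻¹)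

In the flask X stands at 32.8%, under the J ceiling of 50.0%, with 17% of the charged J still free. The main reason for that conversion is the shrinking supply of J: the same flask with that shrinking taken away has 74.0% of its Q converted, 41 points more. The neighbour charged with 0.20 M of J has a ceiling of 20.0%, and its X stands at 14.1%.

(The runs were generated by integration from invented constants; scatter was added.)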